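## Retrosynthetic overview

- The target (rings A to G, joined only by ether oxygens) comes from its octadecamethyl ether by global O-demethylation. That ether is cut at the oxygen between C1 of ring C and C4 of ring B, giving a pentamer phenol (rings C to G) and a dimer iodide (rings A and B).
- The strategy rests on ring C: C1 to C5 each carry an oxygen (C1–O–ring B, C2–O–ring D, hydroxyls on C3, C4 and C5) and C6 carries hydrogen. C1 to C4 with their oxygens come from a squarate and C5–C6 from a 1-methoxyvinyl unit. The C1–C6 bond is closed by thermal ring expansion of a cyclobutenone.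
- The cyclobutenone comes from a mixed methyl aryl squarate (aryl = tetramer D to G) by addition of 1-methoxyvinyllithium and O-methylation. The mixed squarate comes from the tetramer phenol and a chloro methoxy squarate made from dimethyl squarate.
- The tetramer phenol is built by three Ullmann etherifications, each joining a flanked phenol to an unflanked aryl halide (D+E, F+G, DE+FG), followed by sterically directed C–H borylation and oxidation on ring D. The dimer iodide comes from 2-bromo-1,3-dimethoxybenzene by C–H borylation, iodination, Ullmann coupling and bromine-to-iodine exchange.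
- Ring order: rings A, B, D, E, F and G are bought as benzene rings; ring C is the only ring formed (step 13).

Key step: step 13

Remark: the target has no stereocentre; the only one met on the way (C4 of cyclobutenone 19, racemic) becomes sp2 in step 13. "DEFG-oxy" means the aryloxy group of phenol 12. Compounds 1, 4, 7, 8, 13, 17, 23 and 26 are taken to be commercial.

## Route

Step 1
Reactants: 1 2,3,4-trimethoxyphenol
Product: 2 6-iodo-2,3,4-trimethoxyphenol
Conditions: NIS, MeCN, 0 °C, dark
Reagents that add atoms: N-iodosuccinimide, O=C1CCC(=O)N1I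
Why: Electrophilic aromatic iodination, in which the free hydroxyl is the strongest donor and its para position is blocked, so iodine should enter ortho to it at C6.

Step 2
Reactants: 2 6-iodo-2,3,4-trimethoxyphenol
Product: 3 2-(benzyloxy)-1-iodo-3,4,5-trimethoxybenzene
Conditions: BnBr, K2CO3, DMF, rt
Reagents that add atoms: benzyl bromide, BrCc1ccccc1
Why: Williamson ether synthesis masks the ring E hydroxyl so that the iodide of the same ring can serve as the electrophile in step 3.

Step 3
Reactants: 3 2-(benzyloxy)-1-iodo-3,4,5-trimethoxybenzene; 4 2,6-dimethoxyphenol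
Product: 5 2-(benzyloxy)-1-(2,6-dimethoxyphenoxy)-3,4,5-trimethoxybenzene (dimer DE benzyl ether)
Conditions: CuI (10 mol%), picolinic acid (20 mol%), K3PO4, DMSO, 100 °C
Reagents that add atoms: none
Why: Ullmann-type copper-catalysed diaryl ether synthesis in its favourable polarity, with the doubly flanked phenol as nucleophile and an aryl iodide bearing only one ortho substituent as electrophile.

Step 4
Reactants: 5 dimer DE benzyl ether
Product: 6 6-(2,6-dimethoxyphenoxy)-2,3,4-trimethoxyphenol (dimer DE phenol)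
Conditions: H2 (1 atm), Pd/C, EtOAc/MeOH, rt
Reagents that add atoms: none
Why: Hydrogenolysis cleaves the benzyl ether and leaves diaryl and methyl aryl ethers untouched.

Step 5
Reactants: 7 4-bromo-2,6-dimethoxyphenol; 8 5-iodo-1,2,3-trimethoxybenzene
Product: 9 5-bromo-1,3-dimethoxy-2-(3,4,5-trimethoxyphenoxy)benzene (dimer FG bromide)
Conditions: CuI (10 mol%), N,N-dimethylglycine hydrochloride (30 mol%), Cs2CO3, dioxane, 90 °C, 8 in excess
Reagents that add atoms: none
Why: Chemoselective Ullmann etherification, since the aryl iodide reacts at a temperature at which the bromide of 7, deactivated further by its para phenoxide, should stay intact.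

Step 6
Reactants: 6 dimer DE phenol; 9 dimer FG bromide
Product: 10 1-(2,6-dimethoxyphenoxy)-2-[3,5-dimethoxy-4-(3,4,5-trimethoxyphenoxy)phenoxy]-3,4,5-trimethoxybenzene (tetramer DEFG arene)
Conditions: CuI (10 mol%), picolinic acid (20 mol%), K3PO4, DMSO, 110 °C
Reagents that add atoms: none
Why: Ullmann etherification of a flanked phenol with an aryl bromide that has two ortho hydrogens, and 9 carries the only carbon–halogen bond in the flask.

Step 7
Reactants: 10 tetramer DEFG arene
Product: 11 2-(4-{2-[3,5-dimethoxy-4-(3,4,5-trimethoxyphenoxy)phenoxy]-3,4,5-trimethoxyphenoxy}-3,5-dimethoxyphenyl)-4,4,5,5-tetramethyl-1,3,2-dioxaborolane (tetramer DEFG boronate)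
Conditions: [Ir(OMe)(cod)]2 (1.5 mol%), 4,4'-di-tert-butyl-2,2'-bipyridine (3 mol%), B2pin2, THF, 80 °C
Reagents that add atoms: bis(pinacolato)diboron, CC1(C)OB(OC1(C)C)B1OC(C)(C)C(C)(C)O1
Why: Iridium-catalysed C–H borylation is sterically controlled, and the hydrogen para to the ether oxygen of ring D is the only aromatic C–H of 10 without an ortho substituent.

Step 8
Reactants: 11 tetramer DEFG boronate
Product: 12 4-{2-[3,5-dimethoxy-4-(3,4,5-trimethoxyphenoxy)phenoxy]-3,4,5-trimethoxyphenoxy}-3,5-dimethoxyphenol (tetramer DEFG phenol)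
Conditions: 30% H2O2, aq. NaOH, THF, 0 °C; then aq. Na2S2O3/NH4Cl
Reagents that add atoms: hydrogen peroxide, OO
Why: Oxidation of the arylboronate by hydroperoxide (1,2-shift of the aryl group from boron to oxygen, then hydrolysis) gives the phenol at the borylated carbon.

Step 9
Reactants: 13 dimethyl squarate
Product: 14 sodium 2-methoxy-3,4-dioxocyclobut-1-en-1-olate
Conditions: NaOH (1.0 equiv), THF/H2O, 0 °C to rt; evaporate, dry
Reagents that add atoms: sodium hydroxide, [Na+].[OH-]
Why: Addition–elimination hydrolysis of one vinylogous ester, stopping at the mono-salt because the enolate anion is deactivated toward a second attack.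

Step 10
Reactants: 14 sodium 2-methoxy-3,4-dioxocyclobut-1-en-1-olate
Product: 15 3-chloro-4-methoxycyclobut-3-ene-1,2-dione
Conditions: (COCl)2, DMF (cat.), CH2Cl2, 0 °C to rt; used crude
Reagents that add atoms: oxalyl chloride, O=C(Cl)C(Cl)=O
Why: Vilsmeier-type chlorination turns the vinylogous carboxylate into the vinylogous acid chloride, as for ordinary acid chlorides.

Step 11
Reactants: 12 tetramer DEFG phenol; 15 3-chloro-4-methoxycyclobut-3-ene-1,2-dione
Product: 16 3-(DEFG-oxy)-4-methoxycyclobut-3-ene-1,2-dione (mixed aryl methyl squarate)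
Conditions: iPr2NEt, CH2Cl2, −40 to 0 °C
Reagents that add atoms: none
Why: Addition–elimination at the vinylogous acid chloride (O-acylation type) attaches the phenol oxygen, with chloride leaving far more readily than methoxide.

Step 12
Reactants: 16 mixed aryl methyl squarate; 17 methyl vinyl ether
Product: 19 racemic 2-(DEFG-oxy)-3,4-dimethoxy-4-(1-methoxyvinyl)cyclobut-2-en-1-one (key precursor), via lithium cyclobutenolate 18 (not isolated)
Conditions: 17 (excess), tBuLi, THF, −78 to 0 °C; then 16, THF, −78 °C; then MeOTf, −78 to −20 °C; aq. NaHCO3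
Reagents that add atoms: methyl trifluoromethanesulfonate, COS(=O)(=O)C(F)(F)F
Why: 1,2-Addition of 1-methoxyvinyllithium should go to the carbonyl next to the methoxy-bearing carbon, which is conjugated with the weaker aryloxy donor and less shielded than the carbonyl beside the bulky aryloxy group, and the lithium alkoxide is then O-methylated in the flask; the quaternary centre forms racemic and is erased in step 13.

Step 13
Reactants: 19 key precursor
Product: 22 2-(DEFG-oxy)-3,4,5-trimethoxyphenol (pentamer phenol CDEFG with the free hydroxyl on C1 of ring C), via dienylketene 20 (not isolated), via cyclohexadienone 21 (not isolated)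
Conditions: toluene (0.01 M, degassed, base-washed glassware), 110 °C
Reagents that add atoms: none
Why: Heat opens the C1–C4 bond of 19 by conrotatory 4π electrocyclic ring opening to the (Z)-dienylketene 20, whose ketene carbon (future C1) and terminal vinyl carbon (future C6) join in a thermally allowed disrotatory 6π electrocyclisation to dienone 21, and enolisation of the C6 methylene gives the arene and the C1 hydroxyl. The closest known reaction type is the Moore rearrangement of squarate-derived 4-alkenyl-4-alkoxy- or 4-hydroxycyclobutenones to highly oxygenated phenols and hydroquinone ethers. Ring C, a six-membered carbocycle, is closed by this 6π electrocyclisation through the C1–C6 bond, with all five oxygens already on their carbons (aryloxy on C2 and methoxy on C3 from the squarate, methoxy on C4 from the capped carbinol, methoxy on C5 from the vinyl ether). No stereocentre is formed, and the racemic quaternary carbon of 19 becomes sp2. The step needs the 1-methoxyvinyl group to rotate inward during ring opening, which is secured by the strong outward preference of the methoxy donor on the tetrahedral carbon; a ketene from the opposite rotation can only close back to 19. Dilution and the absence of nucleophiles and acid should keep the ketene from being trapped and the enol ether from hydrolysis, and only the ketene oxygen ends up free, so step 18 needs no protecting-group work.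

Step 14
Reactants: 23 2-bromo-1,3-dimethoxybenzene
Product: 24 2-(4-bromo-3,5-dimethoxyphenyl)-4,4,5,5-tetramethyl-1,3,2-dioxaborolane
Conditions: [Ir(OMe)(cod)]2 (1 mol%), 4,4'-di-tert-butyl-2,2'-bipyridine (2 mol%), B2pin2, THF, 80 °C
Reagents that add atoms: bis(pinacolato)diboron, CC1(C)OB(OC1(C)C)B1OC(C)(C)C(C)(C)O1
Why: Sterically controlled iridium-catalysed C–H borylation of a 1,2,3-trisubstituted benzene goes to C5, the only C–H without an ortho substituent, and tolerates the aryl bromide.

Step 15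
Reactants: 24 2-(4-bromo-3,5-dimethoxyphenyl)-4,4,5,5-tetramethyl-1,3,2-dioxaborolane
Product: 25 2-bromo-5-iodo-1,3-dimethoxybenzene
Conditions: CuI (10 mol%), 1,10-phenanthroline (20 mol%), KI, MeOH/H2O, air, 80 °C
Reagents that add atoms: potassium iodide, [K+].[I-]
Why: Copper-catalysed aerobic iododeboronation replaces the boronate ipso by iodine, giving two halogens of different reactivity on ring B.

Step 16
Reactants: 25 2-bromo-5-iodo-1,3-dimethoxybenzene; 26 2,4,6-trimethoxyphenol
Product: 27 2-bromo-1,3-dimethoxy-5-(2,4,6-trimethoxyphenoxy)benzene (dimer AB bromide)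
Conditions: CuI (10 mol%), N,N-dimethylglycine hydrochloride (30 mol%), Cs2CO3, dioxane, 90 °C, argon
Reagents that add atoms: none
Why: Chemoselective Ullmann etherification at the unhindered iodide, while the bromide between two methoxy groups is both less reactive and shielded.

Step 17
Reactants: 27 dimer AB bromide
Product: 29 2-iodo-1,3-dimethoxy-5-(2,4,6-trimethoxyphenoxy)benzene (dimer AB iodide), via aryllithium 28 (not isolated)
Conditions: nBuLi, THF, −78 °C; then I2, THF, −78 °C to rt
Reagents that add atoms: iodine, II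
Why: Bromine–lithium exchange is much faster than ortho-lithiation at −78 °C and gives an aryllithium stabilised by two ortho methoxy groups, which iodine traps at the same carbon.

Step 18
Reactants: 22 pentamer phenol CDEFG; 29 dimer AB iodide
Product: 30 octadecamethyl ether of the target (permethylated heptamer ABCDEFG)
Conditions: CuI (20 mol%), picolinic acid (40 mol%), K3PO4, DMSO, 110 °C, argon
Reagents that add atoms: none
Why: Ullmann-type etherification under conditions suited to hindered partners, using the iodide because ring B must react at a carbon flanked by two methoxy groups; these are small and can coordinate copper.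

Step 19
Reactants: 30 octadecamethyl ether of the target
Product: 31 CNP0292517.0 (target)
Conditions: BBr3 (excess), CH2Cl2, −78 °C to rt; then MeOH, H2O; work-up under argon
Reagents that add atoms: none
Why: Lewis-acid cleavage of the eighteen aryl methyl ethers by BBr3 (bromide attacks the methyl group of the boron-complexed ether), while the diaryl ether bonds, which offer no alkyl carbon for attack, should persist.

## Compound list

1 | 2,3,4-trimethoxyphenol | COc1ccc(O)c(OC)c1OC | starting material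
2 | 6-iodo-2,3,4-trimethoxyphenol | COc1cc(I)c(O)c(OC)c1OC | intermediate
3 | 2-(benzyloxy)-1-iodo-3,4,5-trimethoxybenzene | COc1cc(I)c(OCc2ccccc2)c(OC)c1OC | intermediate
4 | 2,6-dimethoxyphenol | COc1cccc(OC)c1O | starting material
5 | 2-(benzyloxy)-1-(2,6-dimethoxyphenoxy)-3,4,5-trimethoxybenzene (dimer DE benzyl ether) | COc1cc(Oc2c(OC)cccc2OC)c(OCc2ccccc2)c(OC)c1OC | intermediate
6 | 6-(2,6-dimethoxyphenoxy)-2,3,4-trimethoxyphenol (dimer DE phenol) | COc1cc(Oc2c(OC)cccc2OC)c(O)c(OC)c1OC | intermediate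
7 | 4-bromo-2,6-dimethoxyphenol | COc1cc(Br)cc(OC)c1O | starting material
8 | 5-iodo-1,2,3-trimethoxybenzene | COc1cc(I)cc(OC)c1OC | starting material
9 | 5-bromo-1,3-dimethoxy-2-(3,4,5-trimethoxyphenoxy)benzene (dimer FG bromide) | COc1cc(Br)cc(OC)c1Oc1cc(OC)c(OC)c(OC)c1 | intermediate
10 | 1-(2,6-dimethoxyphenoxy)-2-[3,5-dimethoxy-4-(3,4,5-trimethoxyphenoxy)phenoxy]-3,4,5-trimethoxybenzene (tetramer DEFG arene) | COc1cccc(OC)c1Oc1cc(OC)c(OC)c(OC)c1Oc1cc(OC)c(Oc2cc(OC)c(OC)c(OC)c2)c(OC)c1 | intermediate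
11 | tetramer DEFG boronate (pinacol boronate on C1 of ring D) | COc1cc(B2OC(C)(C)C(C)(C)O2)cc(OC)c1Oc1cc(OC)c(OC)c(OC)c1Oc1cc(OC)c(Oc2cc(OC)c(OC)c(OC)c2)c(OC)c1 | intermediate
12 | 4-{2-[3,5-dimethoxy-4-(3,4,5-trimethoxyphenoxy)phenoxy]-3,4,5-trimethoxyphenoxy}-3,5-dimethoxyphenol (tetramer DEFG phenol) | COc1cc(O)cc(OC)c1Oc1cc(OC)c(OC)c(OC)c1Oc1cc(OC)c(Oc2cc(OC)c(OC)c(OC)c2)c(OC)c1 | intermediate
13 | dimethyl squarate | COC1=C(OC)C(=O)C1=O | starting material
14 | sodium 2-methoxy-3,4-dioxocyclobut-1-en-1-olate | [Na+].COC1=C([O-])C(=O)C1=O | intermediate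
15 | 3-chloro-4-methoxycyclobut-3-ene-1,2-dione | COC1=C(Cl)C(=O)C1=O | intermediate
16 | 3-(DEFG-oxy)-4-methoxycyclobut-3-ene-1,2-dione (mixed aryl methyl squarate) | COC1=C(Oc2cc(OC)c(Oc3cc(OC)c(OC)c(OC)c3Oc3cc(OC)c(Oc4cc(OC)c(OC)c(OC)c4)c(OC)c3)c(OC)c2)C(=O)C1=O | intermediate
17 | methyl vinyl ether | COC=C | starting material
18 | lithium 3-(DEFG-oxy)-2-methoxy-1-(1-methoxyvinyl)-4-oxocyclobut-2-en-1-olate (racemic) | [Li+].[O-]C1(C(=C)OC)C(OC)=C(Oc2cc(OC)c(Oc3cc(OC)c(OC)c(OC)c3Oc3cc(OC)c(Oc4cc(OC)c(OC)c(OC)c4)c(OC)c3)c(OC)c2)C1=O | intermediate (not isolated)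
19 | racemic 2-(DEFG-oxy)-3,4-dimethoxy-4-(1-methoxyvinyl)cyclobut-2-en-1-one (key precursor) | O=C1C(Oc2cc(OC)c(Oc3cc(OC)c(OC)c(OC)c3Oc3cc(OC)c(Oc4cc(OC)c(OC)c(OC)c4)c(OC)c3)c(OC)c2)=C(OC)C1(OC)C(=C)OC | intermediate
20 | (Z)-2-(DEFG-oxy)-3,4,5-trimethoxyhexa-1,3,5-trien-1-one (dienylketene) | O=C=C(Oc1cc(OC)c(Oc2cc(OC)c(OC)c(OC)c2Oc2cc(OC)c(Oc3cc(OC)c(OC)c(OC)c3)c(OC)c2)c(OC)c1)/C(OC)=C(OC)\C(=C)OC | intermediate (not isolated)
21 | 2-(DEFG-oxy)-3,4,5-trimethoxycyclohexa-2,4-dien-1-one | O=C1CC(OC)=C(OC)C(OC)=C1Oc1cc(OC)c(Oc2cc(OC)c(OC)c(OC)c2Oc2cc(OC)c(Oc3cc(OC)c(OC)c(OC)c3)c(OC)c2)c(OC)c1 | intermediate (not isolated)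
22 | 2-(DEFG-oxy)-3,4,5-trimethoxyphenol (pentamer phenol CDEFG) | COc1cc(O)c(Oc2cc(OC)c(Oc3cc(OC)c(OC)c(OC)c3Oc3cc(OC)c(Oc4cc(OC)c(OC)c(OC)c4)c(OC)c3)c(OC)c2)c(OC)c1OC | intermediate
23 | 2-bromo-1,3-dimethoxybenzene | COc1cccc(OC)c1Br | starting material
24 | 2-(4-bromo-3,5-dimethoxyphenyl)-4,4,5,5-tetramethyl-1,3,2-dioxaborolane | COc1cc(B2OC(C)(C)C(C)(C)O2)cc(OC)c1Br | intermediate
25 | 2-bromo-5-iodo-1,3-dimethoxybenzene | COc1cc(I)cc(OC)c1Br | intermediate
26 | 2,4,6-trimethoxyphenol | COc1cc(OC)c(O)c(OC)c1 | starting material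
27 | 2-bromo-1,3-dimethoxy-5-(2,4,6-trimethoxyphenoxy)benzene (dimer AB bromide) | COc1cc(OC)c(Oc2cc(OC)c(Br)c(OC)c2)c(OC)c1 | intermediate
28 | [2,6-dimethoxy-4-(2,4,6-trimethoxyphenoxy)phenyl]lithium | [Li]c1c(OC)cc(Oc2c(OC)cc(OC)cc2OC)cc1OC | intermediate (not isolated)
29 | 2-iodo-1,3-dimethoxy-5-(2,4,6-trimethoxyphenoxy)benzene (dimer AB iodide) | COc1cc(OC)c(Oc2cc(OC)c(I)c(OC)c2)c(OC)c1 | intermediate
30 | octadecamethyl ether of the target (permethylated heptamer ABCDEFG) | COc1cc(OC)c(Oc2cc(OC)c(Oc3cc(OC)c(OC)c(OC)c3Oc3cc(OC)c(Oc4cc(OC)c(OC)c(OC)c4Oc4cc(OC)c(Oc5cc(OC)c(OC)c(OC)c5)c(OC)c4)c(OC)c3)c(OC)c2)c(OC)c1 | intermediate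
31 | CNP0292517.0 | Oc1cc(O)c(Oc2cc(O)c(Oc3cc(O)c(O)c(O)c3Oc3cc(O)c(Oc4cc(O)c(O)c(O)c4Oc4cc(O)c(Oc5cc(O)c(O)c(O)c5)c(O)c4)c(O)c3)c(O)c2)c(O)c1 | target

## Step count and risks

Total step count: 19. Longest linear sequence: 12 steps (1, 2, 3, 4, 6, 7, 8, 11, 12, 13, 18, 19).

Steps most likely to fail:

1. Step 13 (ring expansion). The methoxy group on the tetrahedral carbon may rotate inward in part, or the dienylketene may be intercepted (dimerisation, addition of adventitious water) before it cyclises, and the enol ether may hydrolyse, so that ring C does not form cleanly. The fallback brings ring C in as a preformed arene and sets out from boronate 11. 3,4,5-Trimethoxyphenol would be ortho-formylated (MgCl2, Et3N, paraformaldehyde, MeCN, reflux) to 2-hydroxy-4,5,6-trimethoxybenzaldehyde F1 and benzylated (BnBr, K2CO3, DMF) to 2-(benzyloxy)-4,5,6-trimethoxybenzaldehyde F2. Baeyer–Villiger oxidation (mCPBA, CH2Cl2) would give 2-(benzyloxy)-4,5,6-trimethoxyphenyl formate F3, and methanolysis (K2CO3, MeOH) 6-(benzyloxy)-2,3,4-trimethoxyphenol F4. Boronate 11 would be converted by copper-mediated bromodeboronation (CuBr2, MeOH/H2O, 80 °C) into the tetramer DEFG bromide F5. Ullmann coupling of F4 with F5 (CuI, picolinic acid, K3PO4, DMSO, 110 °C) would give the benzyl ether of the pentamer phenol F6, and hydrogenolysis (H2, Pd/C) comes back to the route at 22.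

2. Step 12 (vinyllithium addition). Addition may divide between the two squarate carbonyls, or the organolithium may displace the aryloxide by conjugate addition–elimination, so that the oxygen pattern of 19 is not secured. The fallback removes the regiochemical question by symmetry and sets out from 12. Two equivalents of 12 and 3,4-dichlorocyclobut-3-ene-1,2-dione (iPr2NEt, CH2Cl2, −40 °C) would give 3,4-bis(DEFG-oxy)cyclobut-3-ene-1,2-dione F7. Addition of 1-methoxyvinyllithium (THF, −78 °C) would give the lithium 2,3-bis(DEFG-oxy)-1-(1-methoxyvinyl)-4-oxocyclobut-2-en-1-olate F8, methylated in the flask with MeOTf to racemic 2,3-bis(DEFG-oxy)-4-methoxy-4-(1-methoxyvinyl)cyclobut-2-en-1-one F9. Sodium methoxide (1 equiv, MeOH/THF, −20 °C) would then exchange only the aryloxy group on C3, the vinylogous ester position, by conjugate addition–elimination. This comes back to the route at 19 and releases one equivalent of 12 for re-use.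

3. Step 18 (hindered etherification). Oxidative addition at the iodide flanked by two methoxy groups may be slow, and reduction of the iodide to the arene may outrun C–O bond formation with the ortho-substituted phenol. The fallback reverses the polarity and sets out from 22 and 27. Phenol 22 would be converted (Tf2O, pyridine, CH2Cl2, 0 °C) into the pentamer CDEFG triflate F10. Bromide 27 would be hydroxylated (Pd2(dba)3, tBuXPhos, KOH, dioxane/H2O, 100 °C) to 2,6-dimethoxy-4-(2,4,6-trimethoxyphenoxy)phenol F11. Palladium-catalysed diaryl ether coupling of F10 with F11 (Pd(OAc)2, tBuXPhos, K3PO4, toluene, 100 °C) comes back to the route at 30.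

## Further compounds

F1 | step 13 | 2-hydroxy-4,5,6-trimethoxybenzaldehyde | COc1cc(O)c(C=O)c(OC)c1OC
F2 | step 13 | 2-(benzyloxy)-4,5,6-trimethoxybenzaldehyde | COc1cc(OCc2ccccc2)c(C=O)c(OC)c1OC
F3 | step 13 | 2-(benzyloxy)-4,5,6-trimethoxyphenyl formate | COc1cc(OCc2ccccc2)c(OC=O)c(OC)c1OC
F4 | step 13 | 6-(benzyloxy)-2,3,4-trimethoxyphenol | COc1cc(OCc2ccccc2)c(O)c(OC)c1OC
F5 | step 13 | tetramer DEFG bromide (bromine on C1 of ring D) | COc1cc(Br)cc(OC)c1Oc1cc(OC)c(OC)c(OC)c1Oc1cc(OC)c(Oc2cc(OC)c(OC)c(OC)c2)c(OC)c1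
F6 | step 13 | benzyl ether of pentamer phenol CDEFG | COc1cc(OCc2ccccc2)c(Oc2cc(OC)c(Oc3cc(OC)c(OC)c(OC)c3Oc3cc(OC)c(Oc4cc(OC)c(OC)c(OC)c4)c(OC)c3)c(OC)c2)c(OC)c1OC
F7 | step 12 | 3,4-bis(DEFG-oxy)cyclobut-3-ene-1,2-dione | O=C1C(=O)C(Oc2cc(OC)c(Oc3cc(OC)c(OC)c(OC)c3Oc3cc(OC)c(Oc4cc(OC)c(OC)c(OC)c4)c(OC)c3)c(OC)c2)=C1Oc1cc(OC)c(Oc2cc(OC)c(OC)c(OC)c2Oc2cc(OC)c(Oc3cc(OC)c(OC)c(OC)c3)c(OC)c2)c(OC)c1
F8 | step 12 | lithium 2,3-bis(DEFG-oxy)-1-(1-methoxyvinyl)-4-oxocyclobut-2-en-1-olate (racemic) | [Li+].[O-]C1(C(=C)OC)C(Oc2cc(OC)c(Oc3cc(OC)c(OC)c(OC)c3Oc3cc(OC)c(Oc4cc(OC)c(OC)c(OC)c4)c(OC)c3)c(OC)c2)=C(Oc2cc(OC)c(Oc3cc(OC)c(OC)c(OC)c3Oc3cc(OC)c(Oc4cc(OC)c(OC)c(OC)c4)c(OC)c3)c(OC)c2)C1=O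
F9 | step 12 | racemic 2,3-bis(DEFG-oxy)-4-methoxy-4-(1-methoxyvinyl)cyclobut-2-en-1-one | O=C1C(Oc2cc(OC)c(Oc3cc(OC)c(OC)c(OC)c3Oc3cc(OC)c(Oc4cc(OC)c(OC)c(OC)c4)c(OC)c3)c(OC)c2)=C(Oc2cc(OC)c(Oc3cc(OC)c(OC)c(OC)c3Oc3cc(OC)c(Oc4cc(OC)c(OC)c(OC)c4)c(OC)c3)c(OC)c2)C1(OC)C(=C)OC
F10 | step 18 | pentamer CDEFG triflate (triflate on C1 of ring C) | COc1cc(OS(=O)(=O)C(F)(F)F)c(Oc2cc(OC)c(Oc3cc(OC)c(OC)c(OC)c3Oc3cc(OC)c(Oc4cc(OC)c(OC)c(OC)c4)c(OC)c3)c(OC)c2)c(OC)c1OC
F11 | step 18 | 2,6-dimethoxy-4-(2,4,6-trimethoxyphenoxy)phenol | COc1cc(OC)c(Oc2cc(OC)c(O)c(OC)c2)c(OC)c1
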